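Everything rests on cutting the bond between C7, the benzylic CH2 of dimethoxyphenyl ring A, and C8, the methyl-bearing methine. The feature exploited: C8 hangs on C4 of dienone ring B, para to the C1 carbonyl, so at the phenol oxidation level C8 is benzylic and can hold a configurationally stable, carbamate-bearing carbanion. In the key step an (R)-1-arylethyl carbamate (ring B as silyl-protected allylphenol) is lithiated, borylated with the ring A benzylboronic ester and rearranged: one stereospecific 1,2-metallate shift joins both halves and fixes C8. Retentive protodeboronation with desilylation, then C8-steered para-methoxylative dearomatisation, create C4 and deliver the dienone.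

Key step: step 7

Labels used throughout: ring B is C1 (carbonyl or phenol carbon), C2 (allyl), C3 (H), C4 (carries C8), C5 (OMe), C6 (H). C7 is ArCH2 and C8 is CH(CH3). Assumption: compounds 1 and 7 are taken as purchasable.

Step 1
Reactants: 1 1-(4-hydroxy-2-methoxyphenyl)ethan-1-one
Product: 2 1-[4-(allyloxy)-2-methoxyphenyl]ethan-1-one
Conditions: allyl bromide, K2CO3, acetone, reflux
Reagents that add atoms: allyl bromide, C=CCBr
Why: Williamson ether synthesis: the phenoxide of the acidic para-acylphenol displaces bromide from the allylic halide, and no stereocentre is involved.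

Step 2
Reactants: 2 1-[4-(allyloxy)-2-methoxyphenyl]ethan-1-one
Product: 3 1-(5-allyl-4-hydroxy-2-methoxyphenyl)ethan-1-one
Conditions: PhNEt2, 200 °C, sealed tube
Reagents that add atoms: none
Why: Aromatic Claisen rearrangement ([3,3]-sigmatropic shift, then tautomerisation): the allyl group should migrate to the open ortho position C2, para to the C5 methoxy group, rather than to C6 between the two oxygens, because the methylated C5 oxygen cannot form the chelate with the acetyl group that would fix the ring bonds toward C6.

Step 3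
Reactants: 3 1-(5-allyl-4-hydroxy-2-methoxyphenyl)ethan-1-one
Product: 4 1-[5-allyl-2-methoxy-4-(triisopropylsilyloxy)phenyl]ethan-1-one
Conditions: TIPSCl, imidazole, DMF, rt
Reagents that add atoms: chlorotriisopropylsilane, CC(C)[Si](Cl)(C(C)C)C(C)C
Why: Standard imidazole-promoted O-silylation: the bulky, poorly coordinating silyl ether removes the acidic proton before the organolithium step and shields C6–H.

Step 4
Reactants: 4 1-[5-allyl-2-methoxy-4-(triisopropylsilyloxy)phenyl]ethan-1-one
Product: 5 (1R)-1-[5-allyl-2-methoxy-4-(triisopropylsilyloxy)phenyl]ethan-1-ol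
Conditions: RuCl[(R,R)-TsDPEN](p-cymene) (1 mol%), HCO2H/Et3N 5:2, 30 °C
Reagents that add atoms: none
Why: Noyori asymmetric transfer hydrogenation: the (R,R)-catalyst should deliver hydride to the Si face of the aryl methyl ketone and set the (R)-carbinol centre, while the outer-sphere mechanism leaves the isolated allyl double bond untouched.

Step 5
Reactants: 5 (1R)-1-[5-allyl-2-methoxy-4-(triisopropylsilyloxy)phenyl]ethan-1-ol
Product: 6 (1R)-1-[5-allyl-2-methoxy-4-(triisopropylsilyloxy)phenyl]ethyl N,N-diisopropylcarbamate
Conditions: NaH, THF, 0 °C; iPr2NCOCl, 0 °C to reflux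
Reagents that add atoms: N,N-diisopropylcarbamoyl chloride, CC(C)N(C(C)C)C(=O)Cl
Why: O-acylation of the sodium alkoxide by the carbamoyl chloride leaves the C–O bond at the stereocentre untouched (retention), and the basic medium avoids ionisation of the electron-rich benzylic position.

Step 6
Reactants: 7 4-(chloromethyl)-1,2-dimethoxybenzene (3,4-dimethoxybenzyl chloride)
Product: 8 2-(3,4-dimethoxybenzyl)-4,4,5,5-tetramethyl-1,3,2-dioxaborolane
Conditions: B2pin2, Pd(dba)2 (3 mol%), P(4-MeOC6H4)3 (6 mol%), KOAc, toluene, 50 °C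
Reagents that add atoms: bis(pinacolato)diboron, CC1(C)OB(OC1(C)C)B1OC(C)(C)C(C)(C)O1
Why: Miyaura-type borylation of a benzylic halide: oxidative addition of the C–Cl bond to zerovalent palladium, acetate-assisted transmetallation with B2pin2 and reductive elimination give the primary benzylboronic ester, and the mild temperature limits bibenzyl formation.

Step 7
Reactants: 6 (1R)-1-[5-allyl-2-methoxy-4-(triisopropylsilyloxy)phenyl]ethyl N,N-diisopropylcarbamate; 8 2-(3,4-dimethoxybenzyl)-4,4,5,5-tetramethyl-1,3,2-dioxaborolane
Product: 11 2-{(2R)-2-[5-allyl-2-methoxy-4-(triisopropylsilyloxy)phenyl]-1-(3,4-dimethoxyphenyl)propan-2-yl}-4,4,5,5-tetramethyl-1,3,2-dioxaborolane, via lithiated carbamate 9 (not isolated), via lithium boronate complex 10 (not isolated)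
Conditions: sBuLi, Et2O, −78 °C, 1 h; 8 in Et2O, −78 °C, 2 h; then −78 °C to rt, 16 h
Reagents that add atoms: none
Why: Guided by the carbamate carbonyl, sBuLi removes the benzylic C8–H of 6 with retention to give the configurationally stable tertiary organolithium 9, which is trapped at the boron of 8 with retention to give boronate 10. On warming, the 3,4-dimethoxybenzyl group migrates from boron to C8 antiperiplanar to the departing carbamate (1,2-metallate rearrangement, inversion at C8), and this forms the C7–C8 bond. The reaction type is the lithiation–borylation of secondary benzylic carbamates, a Matteson-type homologation with a chiral carbenoid. No ring is closed. The C8 configuration is controlled only by the (R)-carbinol centre of 6 through the retention, retention, inversion sequence, so the benzyl group takes the place of the carbamate with net inversion and boron stands where hydrogen will end. The step needs deprotonation at C8–H in preference to the allylic ArCH2 and to C6–H, which the complex-induced proximity effect of the carbamate, the diamine-free Et2O medium at −78 °C and the bulky OTIPS group should secure, while the unhindered primary boronic ester should make boronate formation irreversible.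

Step 8
Reactants: 11 2-{(2R)-2-[5-allyl-2-methoxy-4-(triisopropylsilyloxy)phenyl]-1-(3,4-dimethoxyphenyl)propan-2-yl}-4,4,5,5-tetramethyl-1,3,2-dioxaborolane
Product: 13 2-allyl-4-[(2R)-1-(3,4-dimethoxyphenyl)propan-2-yl]-5-methoxyphenol, via free phenol boronic ester 12 (not isolated)
Conditions: TBAF·3H2O (4 equiv), toluene, rt to 45 °C
Reagents that add atoms: none
Why: Fluoride-mediated protodeboronation of a tertiary benzylic boronic ester: fluoride first cleaves the aryl silyl ether and then adds to boron, and hydrogen-bonded water protonates the C8–B bond from the front (SE2, retention), so hydrogen takes the place of boron and C8 stays (R).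

Step 9
Reactants: 13 2-allyl-4-[(2R)-1-(3,4-dimethoxyphenyl)propan-2-yl]-5-methoxyphenol
Product: 14 (4R)-2-allyl-4-[(2R)-1-(3,4-dimethoxyphenyl)propan-2-yl]-4,5-dimethoxycyclohexa-2,5-dien-1-one
Conditions: PhI(OAc)2, MeOH, −20 to 0 °C
Reagents that add atoms: methanol, CO
Why: Hypervalent (trivalent) iodine oxidative dearomatisation of a para-alkylphenol: methanol as solvent captures the activated ring at C4, para to oxygen and next to the donating C5 methoxy group; with C8–H lying in the ring plane beside that methoxy group (least A(1,3) strain) the CH2Ar arm covers one face, so methanol should enter anti to it on the side of the C8 methyl group to give (4R), and the minor C4 epimer is removed by chromatography.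

Compound list
1 | 1-(4-hydroxy-2-methoxyphenyl)ethan-1-one | CC(=O)c1ccc(O)cc1OC | starting material
2 | 1-[4-(allyloxy)-2-methoxyphenyl]ethan-1-one | CC(=O)c1ccc(OCC=C)cc1OC | intermediate
3 | 1-(5-allyl-4-hydroxy-2-methoxyphenyl)ethan-1-one | CC(=O)c1cc(CC=C)c(O)cc1OC | intermediate
4 | 1-[5-allyl-2-methoxy-4-(triisopropylsilyloxy)phenyl]ethan-1-one | CC(=O)c1cc(CC=C)c(O[Si](C(C)C)(C(C)C)C(C)C)cc1OC | intermediate
5 | (1R)-1-[5-allyl-2-methoxy-4-(triisopropylsilyloxy)phenyl]ethan-1-ol | C[C@@H](O)c1cc(CC=C)c(O[Si](C(C)C)(C(C)C)C(C)C)cc1OC | intermediate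
6 | (1R)-1-[5-allyl-2-methoxy-4-(triisopropylsilyloxy)phenyl]ethyl N,N-diisopropylcarbamate | C[C@@H](OC(=O)N(C(C)C)C(C)C)c1cc(CC=C)c(O[Si](C(C)C)(C(C)C)C(C)C)cc1OC | intermediate
7 | 4-(chloromethyl)-1,2-dimethoxybenzene | COc1ccc(CCl)cc1OC | starting material
8 | 2-(3,4-dimethoxybenzyl)-4,4,5,5-tetramethyl-1,3,2-dioxaborolane | COc1ccc(CB2OC(C)(C)C(C)(C)O2)cc1OC | intermediate
9 | lithiated carbamate: 6 with lithium in place of the C8 hydrogen, (R), retention | C[C@@]([Li])(OC(=O)N(C(C)C)C(C)C)c1cc(CC=C)c(O[Si](C(C)C)(C(C)C)C(C)C)cc1OC | intermediate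
10 | lithium boronate complex: boron of 8 bound to C8 of 9, (R), carbamate still in place | [Li+].C[C@@]([B-]1(Cc2ccc(OC)c(OC)c2)OC(C)(C)C(C)(C)O1)(OC(=O)N(C(C)C)C(C)C)c1cc(CC=C)c(O[Si](C(C)C)(C(C)C)C(C)C)cc1OC | intermediate
11 | 2-{(2R)-2-[5-allyl-2-methoxy-4-(triisopropylsilyloxy)phenyl]-1-(3,4-dimethoxyphenyl)propan-2-yl}-4,4,5,5-tetramethyl-1,3,2-dioxaborolane | C[C@](B1OC(C)(C)C(C)(C)O1)(Cc1ccc(OC)c(OC)c1)c1cc(CC=C)c(O[Si](C(C)C)(C(C)C)C(C)C)cc1OC | intermediate
12 | 2-allyl-4-[(2R)-1-(3,4-dimethoxyphenyl)-2-(4,4,5,5-tetramethyl-1,3,2-dioxaborolan-2-yl)propan-2-yl]-5-methoxyphenol | C[C@](B1OC(C)(C)C(C)(C)O1)(Cc1ccc(OC)c(OC)c1)c1cc(CC=C)c(O)cc1OC | intermediate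
13 | 2-allyl-4-[(2R)-1-(3,4-dimethoxyphenyl)propan-2-yl]-5-methoxyphenol | C=CCc1cc([C@H](C)Cc2ccc(OC)c(OC)c2)c(OC)cc1O | intermediate
14 | (4R)-2-allyl-4-[(2R)-1-(3,4-dimethoxyphenyl)propan-2-yl]-4,5-dimethoxycyclohexa-2,5-dien-1-one | C=CCC1=C[C@](OC)([C@H](C)Cc2ccc(OC)c(OC)c2)C(OC)=CC1=O | target

Total step count: 9. Longest linear sequence: 8 steps (steps 1 to 5, then 7 to 9).

Steps most likely to fail

Step 7. The base may metalate the doubly activated allylic ArCH2 or C6–H instead of C8–H. The organolithium may also lose its configuration before it is borylated. The fallback reverses the roles of the partners, so that the ring B half never meets sBuLi and C8 travels as a configurationally stable C–B centre. It sets out from 5 and comes back at 13. Alcohol 5 is dehydrated (MsCl, Et3N, CH2Cl2) to the vinylarene (2-allyl-4-ethenyl-5-methoxyphenoxy)triisopropylsilane F1. Markovnikov hydroboration with HBpin follows (CuCl, KOtBu, the DTBM-SEGPHOS enantiomer that delivers the S product, toluene). The conjugated vinyl group should react ahead of the isolated allyl group and give the (S)-secondary benzylic boronic ester F2. 3,4-Dimethoxybenzyl alcohol and iPr2NCOCl give 3,4-dimethoxybenzyl N,N-diisopropylcarbamate F3. F3 is deprotonated (sBuLi, TMEDA, Et2O, −78 °C) and treated with F2. The C8 group migrates from boron to C7 with retention and gives the C7-borylated coupling product F4 as a mixture at C7. TBAF·3H2O in toluene (with Mn(OAc)3 and 4-tert-butylcatechol if a radical pathway is needed) removes boron at C7, where no stereocentre remains, and the silyl group, and this gives 13.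

Step 8. Desilylation is fast and leaves an electron-rich phenoxide, which slows the build-up of negative charge at C8 that protodeboronation needs. Forcing conditions could erode retention. The fallback turns the para oxygen into an acceptor-substituted group before boron is removed. It sets out from 11 and comes back at 13. Buffered TBAF/AcOH (THF, 0 °C) removes only the silyl group, and phenol 12 is isolated. TsCl, Et3N and DMAP give the aryl tosylate boronic ester F5. TBAF·3H2O in toluene then protodeboronates the less electron-rich arene with retention to the aryl tosylate F6. KOH in MeOH/THF cleaves the sulfonate to 13.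

Step 9. Facial selectivity in the capture by methanol may be poor, and C6 of ring A may capture the activated ring B in place of the solvent. The fallback separates oxygen delivery from methylation and recycles material. It sets out from 13 and comes back at 14. PhI(OAc)2 in MeCN/H2O at 0 °C gives the para-quinols. The (4R,8R)-para-quinol F7 is separated by chromatography or crystallisation from its (4S,8R)-epimer F8. F8 is returned to 13 by reductive rearomatisation (Zn, AcOH). F7 is O-methylated (MeI, Ag2O, CH2Cl2) to 14.

Further compounds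
F1 | step 7 | (2-allyl-4-ethenyl-5-methoxyphenoxy)triisopropylsilane | C=CCc1cc(C=C)c(OC)cc1O[Si](C(C)C)(C(C)C)C(C)C
F2 | step 7 | 2-{(1S)-1-[5-allyl-2-methoxy-4-(triisopropylsilyloxy)phenyl]ethyl}-4,4,5,5-tetramethyl-1,3,2-dioxaborolane | C=CCc1cc([C@H](C)B2OC(C)(C)C(C)(C)O2)c(OC)cc1O[Si](C(C)C)(C(C)C)C(C)C
F3 | step 7 | 3,4-dimethoxybenzyl N,N-diisopropylcarbamate | COc1ccc(COC(=O)N(C(C)C)C(C)C)cc1OC
F4 | step 7 | 2-{(2R)-2-[5-allyl-2-methoxy-4-(triisopropylsilyloxy)phenyl]-1-(3,4-dimethoxyphenyl)propyl}-4,4,5,5-tetramethyl-1,3,2-dioxaborolane, mixture at C7 | C=CCc1cc([C@H](C)C(B2OC(C)(C)C(C)(C)O2)c2ccc(OC)c(OC)c2)c(OC)cc1O[Si](C(C)C)(C(C)C)C(C)C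
F5 | step 8 | 2-allyl-4-[(2R)-1-(3,4-dimethoxyphenyl)-2-(4,4,5,5-tetramethyl-1,3,2-dioxaborolan-2-yl)propan-2-yl]-5-methoxyphenyl 4-methylbenzenesulfonate | C[C@](B1OC(C)(C)C(C)(C)O1)(Cc1ccc(OC)c(OC)c1)c1cc(CC=C)c(OS(=O)(=O)c2ccc(C)cc2)cc1OC
F6 | step 8 | 2-allyl-4-[(2R)-1-(3,4-dimethoxyphenyl)propan-2-yl]-5-methoxyphenyl 4-methylbenzenesulfonate | C=CCc1cc([C@H](C)Cc2ccc(OC)c(OC)c2)c(OC)cc1OS(=O)(=O)c1ccc(C)cc1
F7 | step 9 | (4R)-2-allyl-4-[(2R)-1-(3,4-dimethoxyphenyl)propan-2-yl]-4-hydroxy-5-methoxycyclohexa-2,5-dien-1-one | C=CCC1=C[C@](O)([C@H](C)Cc2ccc(OC)c(OC)c2)C(OC)=CC1=O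
F8 | step 9 | (4S)-2-allyl-4-[(2R)-1-(3,4-dimethoxyphenyl)propan-2-yl]-4-hydroxy-5-methoxycyclohexa-2,5-dien-1-one | C=CCC1=C[C@@](O)([C@H](C)Cc2ccc(OC)c(OC)c2)C(OC)=CC1=O
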